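**Assumption (chemistry):** flavan numbering (O1, C2 to C8a) and primed benzofuran numbering are used for all intermediates. Silyl ynol ether 21 is assumed to be accessible by the ynolate route of step 11, and this assumption is covered by a fallback.

## Structural features

The target is a (2S)-flavan: benzene ring A is fused to dihydropyran ring C, phenyl ring B sits on C2, and C8 of ring A is bonded to C2' of a benzofuran (furan ring D fused to benzene ring E). Ring A is pentasubstituted, not hexasubstituted: C5 carries OMe, C7 a free OH, C8 the benzofuranyl group, C8a the ring oxygen O1 and C4a the C4 methylene, while C6 alone carries hydrogen. Ring E repeats the pattern with OMe at C4', methyl at C5', OH at C6' and hydrogen at C7'. The single stereocentre C2 has no stereogenic neighbour; it is benzylic and α to oxygen, so strong bases (deprotonation), strong acids (ionisation of C2–O1) and hydrogenolysis all endanger it. The two free phenols on very electron-rich rings are sensitive to oxidation, and the benzofuran C2'=C3' bond to reduction and electrophiles, which argues for silyl protection and a fluoride end game. The real difficulty is the regiocontrolled construction of ring A, whose three oxygens must end in three different states, together with the C8–C2' bond, which is flanked on both sides by oxygen-bearing carbons. The key step exploits the fact that C4a=C8a of ring A can exist beforehand as the enol ether double bond C5=C6 of an (S)-2-phenyl-3,4-dihydro-2H-pyran. The other four ring A carbons then come from a ketene (C5 and C8, the latter already bonded to the benzofuran) and an ynol ether (C6 and C7).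

## Logic of the disconnections

**28 to 27 to 26.** The two O–Si bonds (oxygens at C7 and C6') and then the O–CH3 bond at C5 are cut. The reason is that 26 leaves the key step with the three ring A oxygens already differentiated (free OH at C5, silyl ether at C7, ring ether at C8a). The gain is that no selective protection is needed and a single fluoride treatment ends the synthesis. The demand is a methylation base that spares aryl silyl ethers and a buffered fluoride source, so that the electron-rich bisphenol 28 does not meet base and air.

**26 to 18 and 21.** The bonds C5–C6, C7–C8 and C4a–C5 are cut. With them goes C8–C8a, which the forward step makes by the 1,2-shift of the dihydropyranyl carbon from the carbonyl carbon (future C5) to the diazo carbon (future C8); in 18 only this acyl substituent can migrate. The reason is that the most substituted ring is taken apart into two open-chain partners while the C8–C2' bond and the stereocentre are carried through untouched. The gain is that the arene problem, the hindered biaryl bond and the oxygen differentiation disappear together. The demand is threefold: the Wolff shift must outrun other carbene chemistry, the [2+2] addition of 21 must have the right orientation, and the 6π closure must engage the enol ether carbon and not C3' of the benzofuran.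

**18 to 17.** The C=N2 bond is cut. The CH2 group of 17 is activated by the ketone and by the heteroaryl ring, so the diazo group can be introduced last and handled only once. The demand is a base strong enough for this CH2 but harmless to C2–H.

**17 to 15 and 5.** The CH2–C(=O) bond is cut. The CH2 side becomes the nucleophile (the enediolate of 15, whose carboxyl carbon is later lost as CO2) and the dihydropyran side the electrophile. The reverse polarity would need metalation next to the ring oxygen with alkyllithium bases that also threaten the benzylic C2–H, and an enolisable acyl partner that such a nucleophile would deprotonate. The gain is two fragments of similar size, each derived from a one-ring starting material. The demand is 1,2-addition to an unsaturated ester and decarboxylation under mild acid.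

**5 to 4 to 3 to 1.** In 5 the C6–CO2Me bond is cut (carbonylation), in 4 the O–P bond (enolate trapping), and in 3 the acyl C–O bond and the C–H bond at the stereocentre. The reason is that the stereocentre is then set first, by catalytic reduction of an aryl ketone. The gain is that one achiral keto acid supplies C2, C3, C4, C4a and C8a. The demand is high enantioselectivity in the reduction and oxidative addition of palladium into an enol C–O bond.

**15 to 13 to 10 and 11.** 15 and 13 differ only in oxidation level. In 13 the bonds O1'–C2' and C3a'–C3' are cut. The reason is that coupling followed by cyclisation under weakly basic conditions keeps the silyl ether, which strongly basic or high-temperature benzofuran syntheses would not. The gain is ring D and the two-carbon side chain in one step. The demand is that the iodine of 10 sits on the carbon between OH and OMe.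

**10 to 9 to 7 to 6.** The C–I bond, then the C–O bond of the new hydroxyl (through the C–B bond of 8), then the O–Si bond are cut. The reason is that 6 already holds OMe, methyl and OH in the right order, and the missing oxygen belongs at the only sterically free C–H. The demand is that iodination choose between the two positions ortho to the new hydroxyl.

**21 to 19.** The O–Si bond is cut and the C≡C–O unit is traced to the two carbons of 19. The demand is that halogen–metal exchange outrun deprotonation and that silylation occur at oxygen.

## Other disconnections considered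

**Alternative 1:** The cut is through O1–C8a and C4–C4a, so that ring C is closed last on a finished ring A.

- *Forward step:* CsF would unmask aryne A2 from silyl triflate A1; the oxygen of (S)-2-phenyloxetane A3 would add at C8a, and the aryl anion left at C4a would have to open the activated four-membered ring at its CH2 carbon to give dibenzyl ether A4.
- *In favour:* both ring C bonds form in one operation, the stereocentre is bought in a small building block, and no diazo compound or photochemistry is needed. On this last point it is better than the chosen plan. The OMe at C5 should direct the oxygen nucleophile to C8a, so the sense of addition is about as well controlled as the [2+2] orientation of the chosen step; here the two are equal.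
- *Against:* A1 needs adjacent silyl and triflate groups next to the hindered biaryl bond and must come from a long series of arene substitutions and a cross-coupling. C8a is shielded by the benzofuranyl group. The carbon transfer from the oxonium oxygen to the neighbouring aryl carbon must pass through a four-membered, front-side arrangement. Ionisation of the benzylic C2–O bond of the activated oxetane would erode the configuration or lead to the 4-phenyl isomer. The final hydrogenolysis of A4 must spare the benzylic C2–O1 bond and C2'=C3'.
- *Comparison:* on structure, it presupposes ring A, the harder ring, which the chosen plan builds. On mechanism, the stereocentre of A3 lies on the activated atom, whereas in 18 it is two carbons from the reacting alkene under neutral conditions. On step economy, it makes two bonds in the key step against three plus a shift, and the way to A1 is longer than the way to 18.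

**Alternative 2:** The cut removes benzene ring E through C4'–C5', C6'–C7' and C3a'–C4'.

- *Forward step:* irradiation of furyl diazo ketone A5 would give ketene A6 by Wolff shift; A6 would add siloxypropyne A7, and 6π closure onto the furan β-carbon would give A8 with a free 4'-OH ready for methylation.
- *In favour:* a monosubstituted heteroarylketene closing onto an aromatic position is the established form of this benzannulation, so this key step is better precedented than the chosen one. The closure has only one site available, and A7 derives from a propionate without the acidic α-hydrogen that complicates 19. On these three points the alternative is the better one. The remote stereocentre is equally safe in both plans.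
- *Against:* ring E is the easier of the two benzene rings. The pentasubstituted ring A with its three different oxygens and the hindered C8–C2' bond would still have to be made by classical arene chemistry on a chiral flavan (halogenation at C8, coupling with a furan, diazoacetylation) before A5 is in hand.
- *Comparison:* on structure, the chosen plan puts its ring-forming step where the difficulty is. On mechanism, both are of the same family, with the alternative closer to known cases. On step economy, the chosen plan is expected to be shorter because A5 is a late, elaborate intermediate.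

**Alternative 3:** The cut is through C3–C4 and O1–C2.

- *Forward step:* a chiral Brønsted acid would dehydrate hydroxybenzyl alcohol A9 to o-quinone methide A10, which would add styrene A11 in an oxa-Diels–Alder reaction to give A12, identical with 27.
- *In favour:* it is the most convergent plan, the stereocentre is set catalytically in the ring-forming step from a commodity alkene, and the end game is the same as in the chosen route. Ring C is made in one step, which equals or betters the three steps (1 to 3) that the chosen plan spends on it.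
- *Against:* A10 has no substituent on its methylene carbon, so it is very reactive and offers the catalyst little to hold; the stereocentre forms at the styrene carbon, far from the acid's binding site. The electron-rich rings of A9 can attack A10 in a Friedel–Crafts sense, and the silyl ethers meet a strong acid. A9 itself requires the complete arene with the biaryl bond.
- *Comparison:* on structure, A9 again presupposes ring A. On mechanism, a cationic stepwise-prone cycloaddition with uncertain enantiocontrol stands against a neutral pericyclic cascade that forms no stereocentre. On step economy, it is good after A9 but poor before it.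

Key step: step 12

## Route

**Step 1**
Reactants: 1 5-oxo-5-phenylpentanoic acid
Product: 3 (S)-6-phenyltetrahydro-2H-pyran-2-one, via hydroxy acid 2 (not isolated)
Conditions: RuCl[(S,S)-TsDPEN](p-cymene) (1 mol%), HCO2H–Et3N (5:2), 40 °C; then TsOH·H2O (cat.), PhMe, 40 °C
Reagents that add atoms: none
Why: Noyori–Ikariya asymmetric transfer hydrogenation of an aryl alkyl ketone, for which the (S,S)-TsDPEN ligand is the one that leads to (S)-1-arylalkanols through the arene/aryl CH–π arrangement during hydride transfer; acid-catalysed lactonisation of 2 then acylates the hydroxyl without breaking the C–O bond at the new stereocentre.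

**Step 2**
Reactants: 3 (S)-6-phenyltetrahydro-2H-pyran-2-one
Product: 4 diphenyl (S)-2-phenyl-3,4-dihydro-2H-pyran-6-yl phosphate
Conditions: KN(SiMe3)2, (PhO)2P(O)Cl, THF–DMPU, −78 °C
Reagents that add atoms: diphenyl chlorophosphate, O=P(Cl)(Oc1ccccc1)Oc1ccccc1
Why: O-phosphorylation of the lactone enolate (ketene acetal phosphate formation); the amide base removes only a proton α to the carbonyl, so the new C=C is the future C4a=C8a and C2–H is untouched.

**Step 3**
Reactants: 4 diphenyl (S)-2-phenyl-3,4-dihydro-2H-pyran-6-yl phosphate
Product: 5 methyl (S)-2-phenyl-3,4-dihydro-2H-pyran-6-carboxylate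
Conditions: Pd(PPh3)4 (5 mol%), CO (1 atm), MeOH, Et3N, DMF, 60 °C
Reagents that add atoms: carbon monoxide, [C-]#[O+]; methanol, CO
Why: Palladium-catalysed methoxycarbonylation of an enol phosphate: zerovalent palladium inserts into the vinylic C–O bond, CO inserts and methanol cleaves the acylpalladium. The weakly basic conditions leave the enol ether and C2 alone, and the carbon delivered by CO is the future C5.

**Step 4**
Reactants: 6 3-methoxy-2-methylphenol
Product: 7 (3-methoxy-2-methylphenoxy)triisopropylsilane
Conditions: i-Pr3SiCl, imidazole, DMF, 40 °C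
Reagents that add atoms: chlorotriisopropylsilane, CC(C)[Si](Cl)(C(C)C)C(C)C
Why: Standard silylation of a phenol; the bulky silyl ether is kept to the end and helps to steer the iodination of step 6.

**Step 5**
Reactants: 7 (3-methoxy-2-methylphenoxy)triisopropylsilane
Product: 9 3-methoxy-4-methyl-5-(triisopropylsilyloxy)phenol, via aryl boronate 8 (not isolated)
Conditions: [Ir(cod)OMe]2 (1.5 mol%), 4,4'-di-tert-butyl-2,2'-bipyridine, B2pin2, THF, 80 °C; then KHSO5 (as 2KHSO5·KHSO4·K2SO4), acetone–H2O, 20 °C
Reagents that add atoms: potassium peroxymonosulfate, [K+].[O-]S(=O)(=O)OO; bis(pinacolato)diboron, CC1(C)OB(OC1(C)C)B1OC(C)(C)C(C)(C)O1 (its boron is present in 8 only)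
Why: Iridium-catalysed C–H borylation is governed by sterics and should go to the one ring C–H without an ortho substituent (meta to both oxygens, para to the methyl); oxidation of the C–B bond in the same flask places the hydroxyl on that carbon, the future C7a'.

**Step 6**
Reactants: 9 3-methoxy-4-methyl-5-(triisopropylsilyloxy)phenol
Product: 10 2-iodo-3-methoxy-4-methyl-5-(triisopropylsilyloxy)phenol
Conditions: N-iodosuccinimide (1.0 equiv), CH2Cl2, −40 → 0 °C
Reagents that add atoms: N-iodosuccinimide, O=C1CCC(=O)N1I
Why: Electrophilic aromatic iodination ortho to the free hydroxyl; of the two ortho positions, C2 (between OH and OMe) is expected to react first because the triisopropylsilyl group, turned away from the neighbouring methyl, covers C6.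

**Step 7**
Reactants: 10 2-iodo-3-methoxy-4-methyl-5-(triisopropylsilyloxy)phenol; 11 but-3-yn-1-ol
Product: 13 2-[4-methoxy-5-methyl-6-(triisopropylsilyloxy)-1-benzofuran-2-yl]ethanol, via alkynylphenol 12 (not isolated)
Conditions: PdCl2(PPh3)2 (3 mol%), CuI (5 mol%), Et3N, DMF, 60 °C
Reagents that add atoms: none
Why: Sonogashira coupling followed by 5-endo-dig cycloisomerisation of the o-alkynylphenol under the same Pd/Cu–amine conditions, a standard benzofuran annulation that forms C3a'–C3' and O1'–C2' without strong base, so the aryl silyl ether survives.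

**Step 8**
Reactants: 13 2-[4-methoxy-5-methyl-6-(triisopropylsilyloxy)-1-benzofuran-2-yl]ethanol
Product: 15 2-[4-methoxy-5-methyl-6-(triisopropylsilyloxy)-1-benzofuran-2-yl]acetic acid, via aldehyde 14 (not isolated)
Conditions: TEMPO (20 mol%), PhI(OAc)2 (2.2 equiv), MeCN–H2O (1:1), 20 °C
Reagents that add atoms: water, O
Why: Nitroxyl-mediated oxidation of a primary alcohol through the aldehyde hydrate to the carboxylic acid; the medium is nearly neutral and the oxidant is selective for the alcohol over the benzofuran and the silyl ether.

**Step 9**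
Reactants: 15 2-[4-methoxy-5-methyl-6-(triisopropylsilyloxy)-1-benzofuran-2-yl]acetic acid; 5 methyl (S)-2-phenyl-3,4-dihydro-2H-pyran-6-carboxylate
Product: 17 2-[4-methoxy-5-methyl-6-(triisopropylsilyloxy)-1-benzofuran-2-yl]-1-[(S)-2-phenyl-3,4-dihydro-2H-pyran-6-yl]ethanone, via keto acid 16 (not isolated)
Conditions: 15, LiN(i-Pr)2 (2.2 equiv), THF, −78 → 0 °C; then 5, −78 → 20 °C; AcOH, H2O, 40 °C
Reagents that add atoms: none
Why: Claisen-type acylation of the dilithium enediolate of an arylacetic acid (Ivanov-type dianion) by a non-enolisable ester, followed by decarboxylation of the β-keto acid on mild acidification. Donation from O1 makes the β-carbon of the unsaturated ester a poor acceptor, so 1,2-addition should prevail, and no alkyllithium comes near the benzylic C2–H.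

**Step 10**
Reactants: 17 2-[4-methoxy-5-methyl-6-(triisopropylsilyloxy)-1-benzofuran-2-yl]-1-[(S)-2-phenyl-3,4-dihydro-2H-pyran-6-yl]ethanone
Product: 18 2-diazo-2-[4-methoxy-5-methyl-6-(triisopropylsilyloxy)-1-benzofuran-2-yl]-1-[(S)-2-phenyl-3,4-dihydro-2H-pyran-6-yl]ethanone
Conditions: 4-acetamidobenzenesulfonyl azide, DBU, MeCN, 0 → 20 °C, dark
Reagents that add atoms: 4-acetamidobenzenesulfonyl azide, CC(=O)Nc1ccc(cc1)S(=O)(=O)N=[N+]=[N-]
Why: Regitz diazo transfer to a methylene group activated by both the ketone and the benzofuranyl ring; an amidine base suffices and does not affect C2. The product is kept cold and dark and used directly.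

**Step 11**
Reactants: 19 ethyl dibromoacetate
Product: 21 (triisopropylsilyloxy)acetylene, via lithium ethynolate 20 (not isolated)
Conditions: t-BuLi (4.0 equiv), THF, −78 → 0 °C (19 added to the base); then i-Pr3SiCl (2.2 equiv), −78 → 20 °C
Reagents that add atoms: chlorotriisopropylsilane, CC(C)[Si](Cl)(C(C)C)C(C)C
Why: Ynolate formation from an α,α-dibromo ester by two bromine–lithium exchanges and loss of ethoxide from the resulting ester dianion; bulky chlorosilanes silylate ynolates at oxygen, which gives the silyl ynol ether.

**Step 12**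
Reactants: 18 2-diazo-2-[4-methoxy-5-methyl-6-(triisopropylsilyloxy)-1-benzofuran-2-yl]-1-[(S)-2-phenyl-3,4-dihydro-2H-pyran-6-yl]ethanone; 21 (triisopropylsilyloxy)acetylene
Product: 26 (S)-8-[4-methoxy-5-methyl-6-(triisopropylsilyloxy)-1-benzofuran-2-yl]-2-phenyl-7-(triisopropylsilyloxy)chroman-5-ol, via ketene 22 (not isolated), via cyclobutenone 23 (not isolated), via dienylketene 24 (not isolated), via cyclohexadienone 25 (not isolated)
Conditions: 21 (2.5 equiv), hν (440 nm LEDs), PhMe (degassed), 20 °C; then 80 °C
Reagents that add atoms: none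
Why: Proposed new method: visible light expels N2 from 18 and the dihydropyranyl carbon shifts from the carbonyl carbon (future C5) to the diazo carbon (future C8) in a Wolff rearrangement, so that ketene 22 carries both the benzofuranyl group and the cyclic enol ether on its α-carbon. The nucleophilic CH carbon of 21 bonds to the ketene carbonyl carbon (C5–C6) and the silyloxy carbon to the α-carbon (C7–C8) in a [2+2] cycloaddition whose orientation is dictated by the ynol ether polarity, giving cyclobutenone 23. Thermal 4π electrocyclic opening of 23 gives dienylketene 24, and the geometric isomer with the dihydropyranyl group cis to the ketene undergoes a disrotatory 6π electrocyclisation that joins the ketene carbon to the enol ether β-carbon (C4a–C5) and so closes ring A as dienone 25, which tautomerises to phenol 26. The closest known reaction type is the Danheiser benzannulation of vinylketenes, generated by photo-Wolff rearrangement of α,β-unsaturated diazo ketones, with siloxyalkynes; it is extended here to a disubstituted ketene whose vinyl arm is a cyclic enol ether. No stereocentre is formed, and C2, two carbons from the reacting alkene, meets only neutral aprotic conditions, so its (S) configuration should be retained. The selectivity needed is closure onto the enol ether carbon and not onto benzofuran C3': the former costs no aromatic stabilisation, and because the opening of 23 is reversible the wrong geometric isomer of 24 can return through 23 and drain through the faster closure. An excess of 21 should keep 22 from dimerising or acylating 26.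

**Step 13**
Reactants: 26 (S)-8-[4-methoxy-5-methyl-6-(triisopropylsilyloxy)-1-benzofuran-2-yl]-2-phenyl-7-(triisopropylsilyloxy)chroman-5-ol
Product: 27 (S)-5-methoxy-8-[4-methoxy-5-methyl-6-(triisopropylsilyloxy)-1-benzofuran-2-yl]-2-phenyl-7-(triisopropylsilyloxy)chroman
Conditions: MeI, K2CO3, acetone, 50 °C
Reagents that add atoms: iodomethane, CI
Why: Williamson O-methylation of the only free phenol; anhydrous carbonate in acetone does not cleave aryl triisopropylsilyl ethers and does not affect C2.

**Step 14**
Reactants: 27 (S)-5-methoxy-8-[4-methoxy-5-methyl-6-(triisopropylsilyloxy)-1-benzofuran-2-yl]-2-phenyl-7-(triisopropylsilyloxy)chroman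
Product: 28 (S)-8-(6-hydroxy-4-methoxy-5-methyl-1-benzofuran-2-yl)-5-methoxy-2-phenylchroman-7-ol (CNP0000229.1)
Conditions: Bu4NF (2.5 equiv), AcOH (2.5 equiv), THF, 0 → 20 °C
Reagents that add atoms: none
Why: Fluoride cleavage of both aryl silyl ethers in one operation; buffering with acetic acid keeps the electron-rich bisphenol from standing as a phenoxide, and neither the methyl ethers nor the C2–O1 bond react.

## Compound list

1 | 5-oxo-5-phenylpentanoic acid | O=C(O)CCCC(=O)c1ccccc1 | starting material
2 | (S)-5-hydroxy-5-phenylpentanoic acid | O=C(O)CCC[C@H](O)c1ccccc1 | intermediate (not isolated)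
3 | (S)-6-phenyltetrahydro-2H-pyran-2-one | O=C1CCC[C@@H](c2ccccc2)O1 | intermediate
4 | diphenyl (S)-2-phenyl-3,4-dihydro-2H-pyran-6-yl phosphate | O=P(Oc1ccccc1)(Oc1ccccc1)OC1=CCC[C@@H](c2ccccc2)O1 | intermediate
5 | methyl (S)-2-phenyl-3,4-dihydro-2H-pyran-6-carboxylate | COC(=O)C1=CCC[C@@H](c2ccccc2)O1 | intermediate
6 | 3-methoxy-2-methylphenol | COc1cccc(O)c1C | starting material
7 | (3-methoxy-2-methylphenoxy)triisopropylsilane | COc1cccc(O[Si](C(C)C)(C(C)C)C(C)C)c1C | intermediate
8 | 2-[3-methoxy-4-methyl-5-(triisopropylsilyloxy)phenyl]-4,4,5,5-tetramethyl-1,3,2-dioxaborolane | COc1cc(B2OC(C)(C)C(C)(C)O2)cc(O[Si](C(C)C)(C(C)C)C(C)C)c1C | intermediate (not isolated)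
9 | 3-methoxy-4-methyl-5-(triisopropylsilyloxy)phenol | COc1cc(O)cc(O[Si](C(C)C)(C(C)C)C(C)C)c1C | intermediate
10 | 2-iodo-3-methoxy-4-methyl-5-(triisopropylsilyloxy)phenol | COc1c(I)c(O)cc(O[Si](C(C)C)(C(C)C)C(C)C)c1C | intermediate
11 | but-3-yn-1-ol | C#CCCO | starting material
12 | 2-(4-hydroxybut-1-yn-1-yl)-3-methoxy-4-methyl-5-(triisopropylsilyloxy)phenol | COc1c(C#CCCO)c(O)cc(O[Si](C(C)C)(C(C)C)C(C)C)c1C | intermediate (not isolated)
13 | 2-[4-methoxy-5-methyl-6-(triisopropylsilyloxy)-1-benzofuran-2-yl]ethanol | OCCc1cc2c(OC)c(C)c(O[Si](C(C)C)(C(C)C)C(C)C)cc2o1 | intermediate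
14 | 2-[4-methoxy-5-methyl-6-(triisopropylsilyloxy)-1-benzofuran-2-yl]acetaldehyde | O=CCc1cc2c(OC)c(C)c(O[Si](C(C)C)(C(C)C)C(C)C)cc2o1 | intermediate (not isolated)
15 | 2-[4-methoxy-5-methyl-6-(triisopropylsilyloxy)-1-benzofuran-2-yl]acetic acid | OC(=O)Cc1cc2c(OC)c(C)c(O[Si](C(C)C)(C(C)C)C(C)C)cc2o1 | intermediate
16 | 2-[4-methoxy-5-methyl-6-(triisopropylsilyloxy)-1-benzofuran-2-yl]-3-oxo-3-[(S)-2-phenyl-3,4-dihydro-2H-pyran-6-yl]propanoic acid (α-carbon unassigned, both epimers) | OC(=O)C(C(=O)C1=CCC[C@@H](c2ccccc2)O1)c1cc2c(OC)c(C)c(O[Si](C(C)C)(C(C)C)C(C)C)cc2o1 | intermediate (not isolated)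
17 | 2-[4-methoxy-5-methyl-6-(triisopropylsilyloxy)-1-benzofuran-2-yl]-1-[(S)-2-phenyl-3,4-dihydro-2H-pyran-6-yl]ethanone | O=C(Cc1cc2c(OC)c(C)c(O[Si](C(C)C)(C(C)C)C(C)C)cc2o1)C1=CCC[C@@H](c2ccccc2)O1 | intermediate
18 | 2-diazo-2-[4-methoxy-5-methyl-6-(triisopropylsilyloxy)-1-benzofuran-2-yl]-1-[(S)-2-phenyl-3,4-dihydro-2H-pyran-6-yl]ethanone | O=C(C1=CCC[C@@H](c2ccccc2)O1)C(=[N+]=[N-])c1cc2c(OC)c(C)c(O[Si](C(C)C)(C(C)C)C(C)C)cc2o1 | intermediate
19 | ethyl dibromoacetate | CCOC(=O)C(Br)Br | starting material
20 | lithium ethynolate | [Li+].[O-]C#C | intermediate (not isolated)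
21 | (triisopropylsilyloxy)acetylene | C#CO[Si](C(C)C)(C(C)C)C(C)C | intermediate
22 | 2-[4-methoxy-5-methyl-6-(triisopropylsilyloxy)-1-benzofuran-2-yl]-2-[(S)-2-phenyl-3,4-dihydro-2H-pyran-6-yl]ethenone (ketene) | O=C=C(C1=CCC[C@@H](c2ccccc2)O1)c1cc2c(OC)c(C)c(O[Si](C(C)C)(C(C)C)C(C)C)cc2o1 | intermediate (not isolated)
23 | 4-[4-methoxy-5-methyl-6-(triisopropylsilyloxy)-1-benzofuran-2-yl]-4-[(S)-2-phenyl-3,4-dihydro-2H-pyran-6-yl]-3-(triisopropylsilyloxy)cyclobut-2-en-1-one (C4 unassigned) | O=C1C=C(O[Si](C(C)C)(C(C)C)C(C)C)C1(C1=CCC[C@@H](c2ccccc2)O1)c1cc2c(OC)c(C)c(O[Si](C(C)C)(C(C)C)C(C)C)cc2o1 | intermediate (not isolated)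
24 | 4-[4-methoxy-5-methyl-6-(triisopropylsilyloxy)-1-benzofuran-2-yl]-4-[(S)-2-phenyl-3,4-dihydro-2H-pyran-6-yl]-3-(triisopropylsilyloxy)buta-1,3-dien-1-one, dihydropyranyl group cis to the ketene | O=C=C/C(O[Si](C(C)C)(C(C)C)C(C)C)=C(\C1=CCC[C@@H](c2ccccc2)O1)c1cc2c(OC)c(C)c(O[Si](C(C)C)(C(C)C)C(C)C)cc2o1 | intermediate (not isolated)
25 | (2S)-8-[4-methoxy-5-methyl-6-(triisopropylsilyloxy)-1-benzofuran-2-yl]-2-phenyl-7-(triisopropylsilyloxy)-2,3,4,4a-tetrahydro-5H-chromen-5-one (C4a unassigned) | O=C1C=C(O[Si](C(C)C)(C(C)C)C(C)C)C(c2cc3c(OC)c(C)c(O[Si](C(C)C)(C(C)C)C(C)C)cc3o2)=C2O[C@H](c3ccccc3)CCC12 | intermediate (not isolated)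
26 | (S)-8-[4-methoxy-5-methyl-6-(triisopropylsilyloxy)-1-benzofuran-2-yl]-2-phenyl-7-(triisopropylsilyloxy)chroman-5-ol | Oc1cc(O[Si](C(C)C)(C(C)C)C(C)C)c(-c2cc3c(OC)c(C)c(O[Si](C(C)C)(C(C)C)C(C)C)cc3o2)c2c1CC[C@@H](c1ccccc1)O2 | intermediate
27 | (S)-5-methoxy-8-[4-methoxy-5-methyl-6-(triisopropylsilyloxy)-1-benzofuran-2-yl]-2-phenyl-7-(triisopropylsilyloxy)chroman | COc1cc(O[Si](C(C)C)(C(C)C)C(C)C)c(-c2cc3c(OC)c(C)c(O[Si](C(C)C)(C(C)C)C(C)C)cc3o2)c2c1CC[C@@H](c1ccccc1)O2 | intermediate
28 | (S)-8-(6-hydroxy-4-methoxy-5-methyl-1-benzofuran-2-yl)-5-methoxy-2-phenylchroman-7-ol (CNP0000229.1) | COc1cc(O)c(-c2cc3c(OC)c(C)c(O)cc3o2)c2c1CC[C@@H](c1ccccc1)O2 | target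

## Step count and risk

Total: 14 steps. Longest linear sequence: 10 steps (steps 4, 5, 6, 7, 8, 9, 10, 12, 13, 14). The ring C branch (steps 1 to 3) joins at step 9 and the ynol ether (step 11) joins at step 12.

**Step 12 (proposed new method, key step).** Three processes may interfere:
- Electrocyclisation onto C3' of the benzofuran in place of the enol ether carbon, if the ring opening places the benzofuranyl group cis to the ketene and that closure is faster than the return to 23.
- Consumption of the hindered, disubstituted ketene by dimerisation or by O-acylation of the phenol being formed, because its [2+2] addition is slower than that of a monosubstituted ketene.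
- Carbene chemistry ahead of the Wolff shift (insertion, or opening of the furan ring next to the carbene carbon).

Fallback with known chemistry, setting out from 10 and coming back at 27: ring A is taken from the purchased natural flavanone (S)-alpinetin F1, which already holds O1, the 5-OMe, the 7-OH and the (S) centre. Silylation (i-Pr3SiCl, imidazole) gives silyl ether F2. Reduction with NaBH4 gives flavan-4-ol F3, and ionic hydrogenation (Et3SiH, CF3CO2H, CH2Cl2, −20 °C) gives flavan F4. Iodination with N-iodosuccinimide is expected at C8, the position next to the tied-back ring oxygen, as in halogenations of 5,7-dioxygenated flavans, giving 8-iodoflavan F5. Stille coupling with Bu3SnC≡CH and Pd(PPh3)4 gives 8-ethynylflavan F6. Sonogashira coupling of F6 with 10 under the conditions of step 7 gives diarylalkyne phenol F7, which cyclises in the same flask to 27, and step 14 follows. The C8–C2' connection is thus made as an aryl–alkyne bond and ring D by cycloisomerisation.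

**Step 11.** The α-hydrogen of 19 is acidic, so proton transfer to t-BuLi may compete with bromine–lithium exchange and divert the sequence away from the parent ynolate. Silylation at carbon in place of oxygen is a second possible leak, since the ynolate carbon is unhindered.

Fallback, setting out from 18 and coming back at 28: the known, distillable ynol ether tert-butoxyacetylene F8 replaces 21 in step 12. Irradiation is carried to completion at 20 °C before heating, because F8 is thermally labile. Ketene 22 then gives tert-butoxy cyclobutenone F9, tert-butoxy dienylketene F10, tert-butoxy dienone F11 and 7-tert-butoxy phenol F12. Methylation as in step 13 gives 7-tert-butoxy methyl ether F13. Bu4NF/AcOH removes the 6'-silyl group to give tert-butyl ether phenol F14. Brief treatment with CF3CO2H in CH2Cl2 at 0 °C (a cation trap may be added) cleaves the aryl tert-butyl ether to 28.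

**Step 6.** Poor regioselectivity is possible: the position between OH and the silyl ether is para to OMe and electronically competitive, so the iodination relies on steric shielding only. Double iodination of the very electron-rich ring is a further risk.

Fallback, setting out from 9 and coming back at 10: the hydroxyl is converted to methoxymethyl ether F15 (MeOCH2Cl, i-Pr2NEt). Directed ortho-lithiation with n-BuLi (THF, 0 °C) occurs at the carbon between the two coordinating groups OCH2OMe and OMe, and quenching with I2 gives iodo methoxymethyl ether F16. Mild acid (HCl, MeOH, 20 °C) removes the acetal and gives 10.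

**Step 9.** Conjugate addition of the enediolate to the unsaturated ester, or incomplete acylation through proton exchange between the enediolate and the product, could lower the conversion.

Fallback, setting out from 4 and 15 and coming back at 17: 4 is converted with Me3SnSnMe3, Pd(PPh3)4 and LiCl into dihydropyranyl stannane F17, and 15 with oxalyl chloride and catalytic DMF into acid chloride F18. Stille acylation of F18 with F17 (PdCl2(PPh3)2, PhMe, 60 °C) gives 17 under neutral conditions. This also bypasses step 3.

## Further compounds

F1 | step 12 | (S)-alpinetin, (S)-7-hydroxy-5-methoxy-2-phenylchroman-4-one (purchased) | COc1cc(O)cc2c1C(=O)C[C@@H](c1ccccc1)O2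
F2 | step 12 | (S)-5-methoxy-2-phenyl-7-(triisopropylsilyloxy)chroman-4-one | COc1cc(O[Si](C(C)C)(C(C)C)C(C)C)cc2c1C(=O)C[C@@H](c1ccccc1)O2
F3 | step 12 | (2S)-5-methoxy-2-phenyl-7-(triisopropylsilyloxy)chroman-4-ol (C4 unassigned) | COc1cc(O[Si](C(C)C)(C(C)C)C(C)C)cc2c1C(O)C[C@@H](c1ccccc1)O2
F4 | step 12 | (S)-5-methoxy-2-phenyl-7-(triisopropylsilyloxy)chroman | COc1cc(O[Si](C(C)C)(C(C)C)C(C)C)cc2c1CC[C@@H](c1ccccc1)O2
F5 | step 12 | (S)-8-iodo-5-methoxy-2-phenyl-7-(triisopropylsilyloxy)chroman | COc1cc(O[Si](C(C)C)(C(C)C)C(C)C)c(I)c2c1CC[C@@H](c1ccccc1)O2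
F6 | step 12 | (S)-8-ethynyl-5-methoxy-2-phenyl-7-(triisopropylsilyloxy)chroman | COc1cc(O[Si](C(C)C)(C(C)C)C(C)C)c(C#C)c2c1CC[C@@H](c1ccccc1)O2
F7 | step 12 | 3-methoxy-2-{[(S)-5-methoxy-2-phenyl-7-(triisopropylsilyloxy)chroman-8-yl]ethynyl}-4-methyl-5-(triisopropylsilyloxy)phenol | COc1cc(O[Si](C(C)C)(C(C)C)C(C)C)c(C#Cc3c(O)cc(O[Si](C(C)C)(C(C)C)C(C)C)c(C)c3OC)c2c1CC[C@@H](c1ccccc1)O2
F8 | step 11 | tert-butoxyacetylene | C#COC(C)(C)C
F9 | step 11 | 3-tert-butoxy-4-[4-methoxy-5-methyl-6-(triisopropylsilyloxy)-1-benzofuran-2-yl]-4-[(S)-2-phenyl-3,4-dihydro-2H-pyran-6-yl]cyclobut-2-en-1-one (C4 unassigned) | O=C1C=C(OC(C)(C)C)C1(C1=CCC[C@@H](c2ccccc2)O1)c1cc2c(OC)c(C)c(O[Si](C(C)C)(C(C)C)C(C)C)cc2o1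
F10 | step 11 | 3-tert-butoxy-4-[4-methoxy-5-methyl-6-(triisopropylsilyloxy)-1-benzofuran-2-yl]-4-[(S)-2-phenyl-3,4-dihydro-2H-pyran-6-yl]buta-1,3-dien-1-one, dihydropyranyl group cis to the ketene | O=C=C/C(OC(C)(C)C)=C(\C1=CCC[C@@H](c2ccccc2)O1)c1cc2c(OC)c(C)c(O[Si](C(C)C)(C(C)C)C(C)C)cc2o1
F11 | step 11 | (2S)-7-tert-butoxy-8-[4-methoxy-5-methyl-6-(triisopropylsilyloxy)-1-benzofuran-2-yl]-2-phenyl-2,3,4,4a-tetrahydro-5H-chromen-5-one (C4a unassigned) | O=C1C=C(OC(C)(C)C)C(c2cc3c(OC)c(C)c(O[Si](C(C)C)(C(C)C)C(C)C)cc3o2)=C2O[C@H](c3ccccc3)CCC12
F12 | step 11 | (S)-7-tert-butoxy-8-[4-methoxy-5-methyl-6-(triisopropylsilyloxy)-1-benzofuran-2-yl]-2-phenylchroman-5-ol | Oc1cc(OC(C)(C)C)c(-c2cc3c(OC)c(C)c(O[Si](C(C)C)(C(C)C)C(C)C)cc3o2)c2c1CC[C@@H](c1ccccc1)O2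
F13 | step 11 | (S)-7-tert-butoxy-5-methoxy-8-[4-methoxy-5-methyl-6-(triisopropylsilyloxy)-1-benzofuran-2-yl]-2-phenylchroman | COc1cc(OC(C)(C)C)c(-c2cc3c(OC)c(C)c(O[Si](C(C)C)(C(C)C)C(C)C)cc3o2)c2c1CC[C@@H](c1ccccc1)O2
F14 | step 11 | 2-[(S)-7-tert-butoxy-5-methoxy-2-phenylchroman-8-yl]-4-methoxy-5-methyl-1-benzofuran-6-ol | COc1cc(OC(C)(C)C)c(-c2cc3c(OC)c(C)c(O)cc3o2)c2c1CC[C@@H](c1ccccc1)O2
F15 | step 6 | [3-methoxy-5-(methoxymethoxy)-2-methylphenoxy]triisopropylsilane | COCOc1cc(O[Si](C(C)C)(C(C)C)C(C)C)c(C)c(OC)c1
F16 | step 6 | [4-iodo-3-methoxy-5-(methoxymethoxy)-2-methylphenoxy]triisopropylsilane | COCOc1cc(O[Si](C(C)C)(C(C)C)C(C)C)c(C)c(OC)c1I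
F17 | step 9 | trimethyl[(S)-2-phenyl-3,4-dihydro-2H-pyran-6-yl]stannane | C[Sn](C)(C)C1=CCC[C@@H](c2ccccc2)O1
F18 | step 9 | 2-[4-methoxy-5-methyl-6-(triisopropylsilyloxy)-1-benzofuran-2-yl]acetyl chloride | O=C(Cl)Cc1cc2c(OC)c(C)c(O[Si](C(C)C)(C(C)C)C(C)C)cc2o1
A1 | alternative 1 | 3-benzyloxy-2-(6-benzyloxy-4-methoxy-5-methyl-1-benzofuran-2-yl)-5-methoxy-6-(trimethylsilyl)phenyl trifluoromethanesulfonate | COc1cc(OCc2ccccc2)c(-c2cc3c(OC)c(C)c(OCc4ccccc4)cc3o2)c(OS(=O)(=O)C(F)(F)F)c1[Si](C)(C)C
A2 | alternative 1 | aryne, 4-benzyloxy-3-(6-benzyloxy-4-methoxy-5-methyl-1-benzofuran-2-yl)-6-methoxybenzyne | COC1=CC(OCc2ccccc2)=C(c2cc3c(OC)c(C)c(OCc4ccccc4)cc3o2)C#C1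
A3 | alternative 1 | (S)-2-phenyloxetane | C1C[C@@H](c2ccccc2)O1
A4 | alternative 1 | (S)-7-benzyloxy-8-(6-benzyloxy-4-methoxy-5-methyl-1-benzofuran-2-yl)-5-methoxy-2-phenylchroman | COc1cc(OCc2ccccc2)c(-c2cc3c(OC)c(C)c(OCc4ccccc4)cc3o2)c2c1CC[C@@H](c1ccccc1)O2
A5 | alternative 2 | 2-diazo-1-{5-[(S)-5-methoxy-2-phenyl-7-(triisopropylsilyloxy)chroman-8-yl]furan-2-yl}ethanone | COc1cc(O[Si](C(C)C)(C(C)C)C(C)C)c(-c2ccc(C(=O)C=[N+]=[N-])o2)c2c1CC[C@@H](c1ccccc1)O2
A6 | alternative 2 | 2-{5-[(S)-5-methoxy-2-phenyl-7-(triisopropylsilyloxy)chroman-8-yl]furan-2-yl}ethenone (ketene) | COc1cc(O[Si](C(C)C)(C(C)C)C(C)C)c(-c2ccc(C=C=O)o2)c2c1CC[C@@H](c1ccccc1)O2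
A7 | alternative 2 | 1-(triisopropylsilyloxy)propyne | CC#CO[Si](C(C)C)(C(C)C)C(C)C
A8 | alternative 2 | 2-[(S)-5-methoxy-2-phenyl-7-(triisopropylsilyloxy)chroman-8-yl]-5-methyl-6-(triisopropylsilyloxy)-1-benzofuran-4-ol | COc1cc(O[Si](C(C)C)(C(C)C)C(C)C)c(-c2cc3c(O)c(C)c(O[Si](C(C)C)(C(C)C)C(C)C)cc3o2)c2c1CC[C@@H](c1ccccc1)O2
A9 | alternative 3 | 2-(hydroxymethyl)-3-methoxy-6-[4-methoxy-5-methyl-6-(triisopropylsilyloxy)-1-benzofuran-2-yl]-5-(triisopropylsilyloxy)phenol | COc1cc(O[Si](C(C)C)(C(C)C)C(C)C)c(-c2cc3c(OC)c(C)c(O[Si](C(C)C)(C(C)C)C(C)C)cc3o2)c(O)c1CO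
A10 | alternative 3 | o-quinone methide, 5-methoxy-2-[4-methoxy-5-methyl-6-(triisopropylsilyloxy)-1-benzofuran-2-yl]-6-methylene-3-(triisopropylsilyloxy)cyclohexa-2,4-dien-1-one | COC1=CC(O[Si](C(C)C)(C(C)C)C(C)C)=C(c2cc3c(OC)c(C)c(O[Si](C(C)C)(C(C)C)C(C)C)cc3o2)C(=O)C1=C
A11 | alternative 3 | styrene | C=Cc1ccccc1
A12 | alternative 3 | (S)-5-methoxy-8-[4-methoxy-5-methyl-6-(triisopropylsilyloxy)-1-benzofuran-2-yl]-2-phenyl-7-(triisopropylsilyloxy)chroman (identical with 27) | COc1cc(O[Si](C(C)C)(C(C)C)C(C)C)c(-c2cc3c(OC)c(C)c(O[Si](C(C)C)(C(C)C)C(C)C)cc3o2)c2c1CC[C@@H](c1ccccc1)O2
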